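The numbers were chosen freely, and the outcome is calculated.

If target in these flasks is made and unmade at the same time, its amount can be estimated from one constant and the substrate present, and I want that constant in hand before I look at any run of them.

| setting | winter | summer | spring |
|---|---|---|---|
| substrate | 0.050 M | 0.050 M | 0.050 M |
| gas | 8.9 mM (held) | 8.9 mM (held) | 8.9 mM (held) |
| time | 4.0 min | 4.0 min | 4.0 min |
| remark | at 20 °C until 50 s, from then on at 50 °C |  |  |
| temperature |  | 20 °C | 50 °C |

    partner → decomposed reagent (k1 = 0.017 s⁻¹, Ea1 = 72.0 kJ mol⁻¹)
    target + released group → side product (k2 = 0.74 M⁻¹ s⁻¹, Ea2 = 40.0 kJ mol⁻¹)
    gas ⇌ partner, rate k3*(csat - [partner]) (k3 = 0.10 s⁻¹, csat = 8.9 mM)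
    substrate + partner ⇌ target + released group (K4 = 9.8, k4 = 1.9 M⁻¹ s⁻¹, Ea4 = 38.0 kJ mol⁻¹, ΔH4 = −20.0 kJ mol⁻¹)
    (constants at 20 °C)

- which flask leads in amount of target, in percent of the substrate charged ("all alike" within 1.5 percentage points) (winter / summer / spring / all alike)
- how much target is there at the end, in percent of the substrate charged: winter
- how much target is there at the end, in percent of the substrate charged: summer
- how much target is there at the end, in percent of the substrate charged: spring

In the first instants of summer, at 20 °C, gas crosses into the solution at 0.890 mM s⁻¹, while partner is lost to decomposition with the constant 0.017 s⁻¹ and to substrate with the constant 0.0950 s⁻¹, so partner rises from nothing to near 4.20 mM. As substrate thins, partner climbs towards 7.61 mM, the upper level at which transfer balances decomposition, higher than that first level. In spring, at 50 °C, decomposition runs 15.5 times faster, so that upper level is 2.45 mM.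

In the middle, target and released group arise in pairs and go in pairs, so their concentrations are equal, and both ways of unmaking target, onward at 0.74 M⁻¹ s⁻¹ and back at 0.194 M⁻¹ s⁻¹, go with [target] squared. Setting making equal to unmaking, the quasi-steady state, gives [target] squared equal to H times [substrate], with H = 15.5 mM in summer. I call H, the forward constant times the upper level of partner divided by the sum of the two unmaking constants, the holding constant. In spring it is 3.83 mM, about a quarter of the summer value. At the full charge of substrate the balance is a fair step in summer, since target turns over in about 38.5 s, less than the 87.2 s substrate needs.

With the balance in place, the net loss of substrate equals the onward unmaking, the onward constant times H times [substrate], a pseudo-first-order decay that integrates to an exponential. Its constant is 0.0115 s⁻¹ in summer and 0.0130 s⁻¹ in spring, close together. So I reckon that summer keeps 6.40% of its substrate and, by the square root of H times [substrate], 14.1% target, while spring ends at 5.82% target. In my reckoning winter decays under the first constant for 50 s, then under the second, and ends on the hot H with 6.04%, slightly above spring. I expect the summer figures to run low, since partner in summer begins near 4.20 mM, less than the 7.61 mM on which my decay is reckoned, but I commit to summer leading by a ratio near 2.42 over spring.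

The forecast names summer as leader, with 10.2% for winter, 23% for summer and 9.5% for spring, holding that when hot “target stays low and is steadily lost”. The simulation gives summer in the lead, with 9.49% in winter, 22.9% in summer and 9.18% in spring.

Summer stands 8.8 percentage points above my figure, and it still holds 12% of its substrate against my 6.40%, so my decay ran too fast, while its target stands at 2.49 times that of spring. Put the substrate at the end of summer into the square root with the holding constant and target comes to 19.6%, still under the 22.9% of that flask. The neighbouring flask is summer read earlier, at 2.5 min, with 29% of its substrate left; the same square root gives 29.8%, and that flask holds 30.2% target.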